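**Retrosynthetic overview**

1. Target 16 is opened by a retro-[4+2]: the cyclohexene C12–C13=C14–C15–C15'–C14' comes from the (12E)-12,14-diene of acid 13 (4π) and the terminal C14'=C15' vinyl of alcohol 15 (2π). The cycloaddition is run last, neat, on the unprotected partners.
2. Acid 13 and alcohol 15 both come from one ester 12 (S-demethylation or hydride reduction).
3. The diene of 12 is built from C12 aldehyde 10 by two Wittig reactions (E-enal, then methylenation).
4. Aldehyde 10 comes from (+)-abietic acid 1 by unzipping ring C: 13,14-cleavage, alkene-transposing reduction of the C14 aldehyde to the exocyclic methylene, and excision of the isopropyl ketone.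
5. Ring order: both decalins (C4, C5, C9, C10 and their primed counterparts) are carried intact from 1; the only ring formed is the central cyclohexene, in the last step.

Assumption: technical (+)-abietic acid, purified once through an amine salt, is the single chiral starting material. Labdane numbering is used, with primes for the alcohol-derived half; C14 of abietane becomes C17 of labdane.

**Route**

Step 1
Reactants: 1 (+)-abietic acid
Product: 2 methyl abietate
Conditions: MeI, K2CO3, DMF, 23 °C
Reagents that add atoms: iodomethane CI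
Why: Carboxylate O-alkylation (SN2 esterification) masks the C18 acid for the hydrazone, enolate and ylide chemistry ahead; C4, C5, C9 and C10 of abietic acid already have the configuration needed in both halves of the target and are not touched here or later.

Step 2
Reactants: 2 methyl abietate
Product: 4 methyl 13-oxo-13,14-secoabiet-7-en-14-al-18-oate, via cis-diol 3 (not isolated)
Conditions: K2OsO4·2H2O (2 mol%), NMO (1.05 equiv), acetone–H2O, 0 → 23 °C; then NaIO4, 23 °C
Reagents that add atoms: N-methylmorpholine N-oxide C[N+]1([O-])CCOCC1; water O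
Why: Upjohn dihydroxylation is expected to go to the more accessible 13,14-alkene of ring C, and in-flask periodate (Malaprade) glycol cleavage opens that ring, leaving C14 as an enal carbon (the future C17) and C13 as an isopropyl ketone; both carbinol centres of 3 vanish, so the face of osmylation does not matter.

Step 3
Reactants: 4 methyl 13-oxo-13,14-secoabiet-7-en-14-al-18-oate
Product: 7 methyl 13-oxo-13,14-secoabiet-8(14)-en-18-oate, via tosylhydrazone 5 (not isolated), via allylic diazene 6 (not isolated)
Conditions: TsNHNH2 (1.05 equiv), THF, 23 °C; then catecholborane, 0 °C; then NaOAc·3H2O, 65 °C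
Reagents that add atoms: none
Why: Kabalka-type reduction of an α,β-unsaturated tosylhydrazone: the aldehyde condenses in preference to the hindered ketone, hydride adds to C=N, loss of sulfinate gives the allylic diazene, and its retro-ene loss of N2 delivers hydrogen to C7 while moving the alkene to the exocyclic 8(17) position; no stereocentre is made and C9–H stays α.

Step 4
Reactants: 7 methyl 13-oxo-13,14-secoabiet-8(14)-en-18-oate
Product: 9 methyl 12-hydroxy-13-oxo-13,14-secoabiet-8(14)-en-18-oate, via potassium enolate 8 (not isolated)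
Conditions: KHMDS, THF, −78 °C; then 2-(phenylsulfonyl)-3-phenyloxaziridine, −78 °C; aq. NH4Cl
Reagents that add atoms: 2-(phenylsulfonyl)-3-phenyloxaziridine O=S(=O)(N1OC1c1ccccc1)c1ccccc1
Why: Kinetic deprotonation by the bulky amide occurs at the C12 methylene rather than the isopropyl methine, and Davis oxaziridine enolate hydroxylation puts the oxygen on C12 (epimer mixture, centre destroyed in step 5); the ester has no α-hydrogen and the exocyclic alkene is inert.

Step 5
Reactants: 9 methyl 12-hydroxy-13-oxo-13,14-secoabiet-8(14)-en-18-oate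
Product: 10 methyl 12-oxo-13,14,15,16-tetranorlabd-8(17)-en-18-oate
Conditions: Pb(OAc)4, MeOH–PhMe 1:1, 0 °C
Reagents that add atoms: none
Why: Criegee oxidative cleavage of the α-hydroxy ketone breaks C12–C13, giving the C12 aldehyde and releasing the isopropyl acyl unit as its methyl ester, under conditions that leave the 1,1-disubstituted alkene alone.

Step 6
Reactants: 10 methyl 12-oxo-13,14,15,16-tetranorlabd-8(17)-en-18-oate
Product: 11 methyl (12E)-14-oxo-15-norlabda-8(17),12-dien-18-oate
Conditions: Ph3P=C(Me)CHO, PhMe, 100 °C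
Reagents that add atoms: 2-(triphenylphosphoranylidene)propanal CC(C=O)=P(c1ccccc1)(c1ccccc1)c1ccccc1
Why: Wittig olefination with a stabilised formyl ylide gives the trisubstituted 2-methyl-2-enal with high E selectivity (chain trans to CHO), which fixes the 12E geometry of both halves of the target.

Step 7
Reactants: 11 methyl (12E)-14-oxo-15-norlabda-8(17),12-dien-18-oate
Product: 12 methyl (12E)-labda-8(17),12,14-trien-18-oate
Conditions: Ph3PCH3Br, KOt-Bu, THF, 0 → 23 °C
Reagents that add atoms: methyltriphenylphosphonium bromide C[P+](c1ccccc1)(c1ccccc1)c1ccccc1.[Br-]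
Why: Wittig methylenation of the enal carbonyl (1,2-addition of the non-stabilised ylide) completes the 12E,14-diene without moving the existing double bonds.

Step 8
Reactants: 12 methyl (12E)-labda-8(17),12,14-trien-18-oate
Product: 13 (12E)-labda-8(17),12,14-trien-18-oic acid
Conditions: NaSEt, DMF, 90 °C; then 0.5 M HCl, 0 °C
Reagents that add atoms: none
Why: SN2 demethylation of the hindered equatorial methyl ester by thiolate at the O-methyl carbon (alkyl–oxygen cleavage) avoids attack at the neopentyl-type carbonyl and leaves the diene and the exocyclic alkene untouched.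

Step 9
Reactants: 12 methyl (12E)-labda-8(17),12,14-trien-18-oate
Product: 15 (12E)-labda-8(17),12,14-trien-18-ol, via C18 aldehyde 14 (not isolated)
Conditions: LiAlH4, THF, 0 → 40 °C; H2O, aq. NaOH
Reagents that add atoms: none
Why: Hydride reduction of the ester (LiAlH4) through the aldehyde gives the neopentyl C18 alcohol; isolated and conjugated alkenes are inert to the reagent.

Step 10
Reactants: 13 (12E)-labda-8(17),12,14-trien-18-oic acid; 15 (12E)-labda-8(17),12,14-trien-18-ol
Product: 16 target (CNP0316988.1)
Conditions: neat, 13:15 = 1:4 (excess 15 recovered), BHT (2 mol%), Ar, sealed tube, 140 °C, 60 h; acid/base extraction, SiO2, then preparative HPLC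
Reagents that add atoms: none
Why: Thermal Diels–Alder cross-dimerisation of unactivated 1,3-dienes (the myrcene → camphorene type): the s-cis 12E,14-diene of 13 adds suprafacially to the terminal C14'=C15' vinyl of 15 with C15–C15' and C12–C14' bond formation (bis-allylic "ortho" orientation) through the endo transition state, which makes the C12 and C14' substituents cis and creates both new stereocentres (12S,14'S on one diene face) without control from the remote decalins, so 16 is taken by preparative HPLC from its facial diastereomer, the trans adduct and the role-reversed hydroxy acid.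

**Compound list**

1 | (+)-abietic acid, abieta-7,13-dien-18-oic acid (4R,5R,9R,10R; 4α-CO2H, 5α-H, 9α-H, 10β-CH3) | CC(C)C1=CC2=CC[C@@H]3[C@](C)(CCC[C@@]3(C)C(=O)O)[C@H]2CC1 | starting material
2 | methyl abietate | CC(C)C1=CC2=CC[C@@H]3[C@](C)(CCC[C@@]3(C)C(=O)OC)[C@H]2CC1 | intermediate
3 | methyl 13,14-cis-dihydroxyabiet-7-en-18-oate (drawn as the 13β,14β-diol; either face gives 4) | CC(C)[C@]1(O)[C@@H](O)C2=CC[C@@H]3[C@](C)(CCC[C@@]3(C)C(=O)OC)[C@H]2CC1 | intermediate (not isolated)
4 | methyl 13-oxo-13,14-secoabiet-7-en-14-al-18-oate (ring-C-opened keto enal; 9α-H) | O=CC1=CC[C@@H]2[C@](C)(CCC[C@@]2(C)C(=O)OC)[C@H]1CCC(=O)C(C)C | intermediate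
5 | C14 (E)-p-toluenesulfonylhydrazone of 4 | Cc1ccc(cc1)S(=O)(=O)N/N=C/C1=CC[C@@H]2[C@](C)(CCC[C@@]2(C)C(=O)OC)[C@H]1CCC(=O)C(C)C | intermediate (not isolated)
6 | methyl 14-diazenyl-13-oxo-13,14-secoabiet-7-en-18-oate (allylic monoalkyl diazene) | N=NCC1=CC[C@@H]2[C@](C)(CCC[C@@]2(C)C(=O)OC)[C@H]1CCC(=O)C(C)C | intermediate (not isolated)
7 | methyl 13-oxo-13,14-secoabiet-8(14)-en-18-oate (exocyclic C8=CH2, 4-methyl-3-oxopentyl chain on C9) | C=C1CC[C@@H]2[C@](C)(CCC[C@@]2(C)C(=O)OC)[C@H]1CCC(=O)C(C)C | intermediate
8 | potassium (Z)-enolate of 7 (C12=C13–O⁻) | C=C1CC[C@@H]2[C@](C)(CCC[C@@]2(C)C(=O)OC)[C@H]1C/C=C(\[O-])C(C)C.[K+] | intermediate (not isolated)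
9 | methyl 12-hydroxy-13-oxo-13,14-secoabiet-8(14)-en-18-oate (C12 epimer mixture, centre not defined) | C=C1CC[C@@H]2[C@](C)(CCC[C@@]2(C)C(=O)OC)[C@H]1CC(O)C(=O)C(C)C | intermediate
10 | methyl 12-oxo-13,14,15,16-tetranorlabd-8(17)-en-18-oate (C12 aldehyde) | C=C1CC[C@@H]2[C@](C)(CCC[C@@]2(C)C(=O)OC)[C@H]1CC=O | intermediate
11 | methyl (12E)-14-oxo-15-norlabda-8(17),12-dien-18-oate | C=C1CC[C@@H]2[C@](C)(CCC[C@@]2(C)C(=O)OC)[C@H]1C/C=C(C)/C=O | intermediate
12 | methyl (12E)-labda-8(17),12,14-trien-18-oate (4R,5R,9S,10R) | C=C1CC[C@@H]2[C@](C)(CCC[C@@]2(C)C(=O)OC)[C@H]1C/C=C(C)/C=C | intermediate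
13 | (12E)-labda-8(17),12,14-trien-18-oic acid (4R,5R,9S,10R) | C=C1CC[C@@H]2[C@](C)(CCC[C@@]2(C)C(=O)O)[C@H]1C/C=C(C)/C=C | intermediate
14 | (12E)-labda-8(17),12,14-trien-18-al | C=C1CC[C@@H]2[C@](C)(CCC[C@@]2(C)C=O)[C@H]1C/C=C(C)/C=C | intermediate (not isolated)
15 | (12E)-labda-8(17),12,14-trien-18-ol (4R,5R,9S,10R) | C=C1CC[C@@H]2[C@](C)(CCC[C@@]2(C)CO)[C@H]1C/C=C(C)/C=C | intermediate
16 | target: cis-[4+2] adduct, acid half 4R,5R,9S,10R,12S, alcohol half 4'R,5'R,9'S,10'R,14'S, 12'E | C=C1CC[C@@H]2[C@](C)(CCC[C@@]2(C)C(=O)O)[C@H]1C[C@@H]1C(C)=CCC[C@@H]1/C(C)=C/C[C@H]1C(=C)CC[C@H]2[C@](C)(CO)CCC[C@]12C | target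

**Totals and risks**

Total step count: 10. Longest linear sequence: 9 (steps 1–7, then step 8 or 9, then step 10).

Steps most likely to fail:

Step 2. The site selectivity for the 13,14-alkene is expected rather than guaranteed; osmylation of the 7,8-alkene would open ring B instead of ring C. The fallback sets out from 2. Buffered peracid epoxidation (mCPBA, NaHCO3, CH2Cl2, −20 °C), where selectivity is governed by alkene nucleophilicity rather than osmate sterics, gives the vinyl epoxide methyl 13β,14β-epoxyabiet-7-en-18-oate F1. Periodic acid (H5IO6, THF–H2O, 0 °C) hydrolyses F1 to diol 3 and cleaves it in the same flask, and the route is rejoined at 4.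

Step 3. Three events run in one flask next to a free ketone; hydrazone formation or borane reduction at C13 would erode the yield. The fallback sets out from 4. NaBH4 (EtOH–CH2Cl2, −78 °C) reduces only the aldehyde to the allylic alcohol methyl 14-hydroxy-13-oxo-13,14-secoabiet-7-en-18-oate F2. Myers reductive transposition (2-nitrobenzenesulfonylhydrazide, PPh3, DEAD, N-methylmorpholine, −30 → 23 °C) then passes through the Mitsunobu adduct N-allyl-N-(2-nitrophenylsulfonyl)hydrazine F3, which loses the sulfinic acid to give the same diazene 6, and the route is rejoined at 7.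

Step 10. This is the weakest step. The two partners carry identical dienes, so the role-reversed cross-adduct (15 as diene, 13 as dienophile) forms at the same rate as 16, and neither the face of attack nor endo/exo is controlled by the remote decalins. Homodimers of 13 and 15, radical oligomers and acid-promoted diene isomerisation in the hot melt are further losses. I expect no more than about 5–10% of 16 from 13 after HPLC. The fallback sets out from 12 and 15. The cycloaddition is run at the ester stage (12:15 = 1:4, neat, BHT, 140 °C), so no free acid is present in the melt and the neutral adducts (diester, hydroxy ester, diol) separate on silica and normal-phase HPLC. This gives the hydroxy ester methyl ester of 16 F4, which is demethylated last (NaSEt, DMF, 90 °C; then dilute HCl), and the route is rejoined at 16. This fallback does not remove the statistical role and facial problem; it removes the isomerisation risk and makes the separation easier.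

**Further compounds**

F1 | step 2 | methyl 13β,14β-epoxyabiet-7-en-18-oate | CC(C)[C@]1(O4)[C@@H]4C2=CC[C@@H]3[C@](C)(CCC[C@@]3(C)C(=O)OC)[C@H]2CC1
F2 | step 3 | methyl 14-hydroxy-13-oxo-13,14-secoabiet-7-en-18-oate | OCC1=CC[C@@H]2[C@](C)(CCC[C@@]2(C)C(=O)OC)[C@H]1CCC(=O)C(C)C
F3 | step 3 | N-allyl-N-(2-nitrophenylsulfonyl)hydrazine derived from F2 | NN(CC1=CC[C@@H]2[C@](C)(CCC[C@@]2(C)C(=O)OC)[C@H]1CCC(=O)C(C)C)S(=O)(=O)c1ccccc1[N+](=O)[O-]
F4 | step 10 | methyl ester of 16 | C=C1CC[C@@H]2[C@](C)(CCC[C@@]2(C)C(=O)OC)[C@H]1C[C@@H]1C(C)=CCC[C@@H]1/C(C)=C/C[C@H]1C(=C)CC[C@H]2[C@](C)(CO)CCC[C@]12C
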